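# Proposed total synthesis of CNP0324832.1 by a lactone-terminated Claisen closure of ring A

## Analysis of the target

The target is an isoflavone (3-aryl-4H-chromen-4-one). The chromenone numbering O1, C2, C3, C4, C4a, C5–C8, C8a is used throughout, also for the same carbons in open-chain intermediates. Ring B is a 4-hydroxyphenyl group on C3 and ring C is the pyranone. Ring A is fully substituted: methoxy at C5, a 3-methylbut-2-enyl (prenyl) group at C6, hydroxyl at C7 and a 2-hydroxy-3-methylbut-3-enyl chain at C8.

The only stereocentre is the secondary allylic carbinol of the C8 chain (R). It has no stereochemical partner, so it must be set absolutely and then carried through unchanged.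

The sensitive groups are the two alkenes that flank the free C7 phenol (acid closes them to chromans or dihydrofurans), the allylic alcohol (ionisation under acid) and the chromenone, which hard nucleophiles open at C2.

The difficulty is ring A. The three oxygens of a phloroglucinol must end up different (methyl ether, free phenol, ring oxygen), and two different five-carbon chains must sit on C6 and C8. Substitution chemistry on the arene does not distinguish these positions.

The strategy rests on one feature. The unit C4–C4a–C5–C6–C7–C8–C8a is an acylphloroglucinol, that is, a folded chain of alternating carbonyl carbons. The hydroxyl of the C8 chain sits on the carbon gamma to C8a, so C8a can be the carbonyl of a five-membered lactone whose ring oxygen is that hydroxyl. Forming the C4a–C8a bond by a Claisen reaction then closes ring A and releases the carbinol in one event.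

## Retrosynthetic reasoning

**20 to 19 (O–Si).** The last bond cut is the O–Si bond of the ring B phenol. That phenol is the only group that needs protection through the basic steps. A triisopropylsilyl ether is chosen because it tolerates carbanions, an amidine base and an amide acetal, and falls to fluoride at the end.

**19 to 17 (O1–C2 and C2–C3).** Ring C is opened at O1–C2 and C2–C3, which removes C2 as a one-carbon unit at the formic acid level and leads to deoxybenzoin 17. Ring C is the part most exposed to bases and nucleophiles, so it is made late. The closure is unambiguous: the ketone of 17 is flanked by the C5 methoxy group and the C8a hydroxyl, so only C8a can become the ring oxygen. The forward reaction must functionalise the benzylic methylene without alkylating the free C7 phenol (via enaminone 18).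

**17 to 16 (C4a–C8a, the key disconnection).** Cutting this one bond undoes the aromaticity of ring A and unfolds it into chain 16. In 16 the lactone carbonyl is C8a, the ketone is C7, the methyl enol ether is C5 and the enone carbonyl is C4. The three ring A oxygens are thus different by construction. The prenyl group and the chiral chain are ordinary substituents on C6 and C8, and the carbinol oxygen is both protected and turned into the leaving group. No regiochemical choice on an arene remains. The forward reaction must make the dienolate attack the lactone through C4a and then aromatise.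

**16 to 15 and 8 (C4–C4a).** The arylacetyl unit brings the ketone whose benzylic methylene is a competing carbon acid, so it is attached last. It is introduced as the N-methoxy-N-methylamide 8, so the ketone appears only on work-up. The nucleophile is the terminal carbon of the dianion of 15. Transferring the whole chain to the lactone enolate from a cyclic enol-lactone donor was set aside: such a donor carries a benzylic methylene more acidic than the lactone and would be deprotonated instead of attacked. Cuts at C6–C7 or C5–C6 would need a carbanion next to that same benzylic ketone.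

**15 to 5 and 13 (C7–C8).** This is a crossed Claisen acylation of the enolate of lactone 5 by acid chloride 14, made from acid 13. The acyl donor has no ketone, so it cannot close onto itself. Its most acidic hydrogens are those of a vinylogous methyl group, which do not interfere at low temperature.

**13 back to 9 and 10.** Acid 13 comes from ester 12, the methyl enol ether of keto ester 11, which is the prenylation product of methyl acetoacetate 9 with prenyl bromide 10. Forming the enol ether at this stage places the methyl group on the future C5 oxygen while it is the only ketone in the molecule. This is how the C5/C7/C8a oxygens are told apart.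

**5 back to 1 and 2.** Lactone 5 carries the stereocentre. It is the cyclised form of hydroxy ester 4, obtained by enantioselective reduction of enone 3. Enone 3 comes from acid chloride 1 and Grignard reagent 2. A reagent-controlled reduction is preferred over a chiral-pool route because it gives the R carbinol in two steps from bulk chemicals.

**8 back to 6.** Amide 8 is made from 4-hydroxyphenylacetic acid 6 by amide formation (7) and silylation.

## Alternatives that were turned down

**Alternative 1:** The carbinol is disconnected instead of ring A. The C8 chain is traced back to an (E)-4-hydroxy-3-methylbut-2-enyl chain on a finished, bis-silylated isoflavone A2. The forward key step is epoxidation of this allylic alcohol with Ti(OiPr)4, D-(−)-diethyl tartrate and tert-butyl hydroperoxide to the (2R,3R)-epoxy alcohol A1. Conversion of the primary alcohol to an iodide and reductive opening with zinc would then move the alkene to the chain end and leave the carbinol on the former epoxide CH.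
- For: face selection on a trisubstituted E allylic alcohol is highly predictable, the hydroxyl directs the oxidant away from the C6 prenyl alkene, and the stereocentre is set late.
- Against: A2 presupposes the hexasubstituted ring A, with two different chains placed on C6 and C8 and the hydrogen-bonded C5 oxygen methylated selectively. That is the real problem of the target and this disconnection leaves it unsolved. The epoxide also sits next to a silyloxy group and would be opened by the phenoxide if the silyl group is lost. Iodide formation and zinc reduction add two steps on a chromenone.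
- Comparison: Alternative 1 is stronger on precedent for the stereo-defining step. The chosen strategy offers a ring A whose substitution pattern follows from chain connectivity and a shorter route.

**Alternative 2:** Ring C is disconnected at C4–C4a. The precursor is the (Z)-3-aryloxy-2-arylacryloyl chloride A4, with ring B already on the future C3 and the complete ring A as the aryloxy group. SnCl4 would promote intramolecular Friedel–Crafts acylation at C4a to give the target triacetate A3.
- For: C4a is the only free position, so the closure is regiochemically forced, and the two halves are joined convergently.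
- Against: a strong Lewis acid and an acid chloride meet a prenyl group, an isopropenyl group and a secondary allylic acetate. Hydrochlorination, cation–alkene cyclisation and ionisation of the allylic acetate (loss of configuration) are all plausible. The attacked position lies between two ortho substituents on a ring deactivated by two acetoxy groups. The Z geometry of the enol ether must be secured. Ring A with its chain and stereocentre still has to be made by other means.
- Comparison: Alternative 2 is as strong as the chosen route on the regiochemistry of ring C closure. The chosen route closes ring C under basic to neutral conditions that the alkenes tolerate and, unlike Alternative 2, also constructs ring A.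

**Alternative 3:** Ring A is assembled from two fragments by Danheiser benzannulation. Heating the 2-alkyl-3-siloxycyclobutenone A6, which carries the silylated R chain, with the prenyl siloxyalkyne A7 would proceed through a vinylketene, a [2+2] adduct and a dienylketene. It would close to the pentasubstituted phenol A5, forming C5–C6, C7–C8 and C4a–C5. The C5 oxygen emerges free, the C7 and C8a oxygens silylated and C4a unsubstituted.
- For: the regiochemistry is dictated by the mechanism, the conditions are neutral and thermal, and the C5 oxygen is differentiated automatically. On this last point it equals the chosen strategy.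
- Against: neither A6 nor A7 is a simple compound, and A6 must itself be built with the chiral chain. After the annulation the route still needs O-methylation, C-acylation of a hindered bis-silyloxy arene at C4a with the arylacetyl unit (Lewis acid next to a prenyl group, or a metalation without a good directing group), desilylation and ring C formation.
- Comparison: Alternative 3 is stronger on precedent for the ring-forming event. The chosen strategy delivers ring A with the C4a acyl group already in place, from cheaper fragments and in fewer steps.

Key step: step 10

## Route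

Remark: 16 is written as the C4a=C5 enone tautomer. After work-up it is expected as a mixture with its C5=C6 double-bond isomer, with enol forms and with epimers at C6 and C8. All of these give the same dienolate in step 10, so the mixture is used as such. Compounds 12–15 are likewise E/Z mixtures of no consequence.

Step 1
Reactants: 1 methyl 4-chloro-4-oxobutanoate; 2 isopropenylmagnesium bromide (CH2=C(CH3)MgBr)
Product: 3 methyl 5-methyl-4-oxohex-5-enoate
Conditions: CuI (5 mol%), THF, −78 °C, 2 added over 1 h; aq. NH4Cl
Reagents that add atoms: none
Why: Copper-catalysed acylation of a Grignard reagent by an acid chloride; at −78 °C with slow addition the acid chloride reacts far faster than the methyl ester or the product enone, so over-addition and conjugate addition should stay minor.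

Step 2
Reactants: 3 methyl 5-methyl-4-oxohex-5-enoate
Product: 5 (5R)-5-(prop-1-en-2-yl)oxolan-2-one, via hydroxy ester 4 (not isolated)
Conditions: (S)-2-methyl-CBS-oxazaborolidine (15 mol%), catecholborane (1.5 equiv), toluene, −78 °C; MeOH quench; then pyridinium p-toluenesulfonate (5 mol%), toluene, 50 °C
Reagents that add atoms: none
Why: Corey–Bakshi–Shibata reduction with 1,2-selectivity; the alpha-branched alkenyl group acts as the large substituent, so the S catalyst should deliver hydride to the face that gives the R carbinol (the same sense as for aryl methyl ketones), and the gamma-hydroxy ester 4 lactonises under mild acid without touching the stereocentre.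

Step 3
Reactants: 6 4-hydroxyphenylacetic acid
Product: 7 2-(4-hydroxyphenyl)-N-methoxy-N-methylacetamide
Conditions: MeNH(OMe)·HCl, EDC·HCl, HOBt, N-methylmorpholine, CH2Cl2/DMF, 0 → 23 °C
Reagents that add atoms: N,O-dimethylhydroxylamine hydrochloride, CNOC.Cl
Why: Carbodiimide amide coupling; the amine outcompetes the phenol for the active ester, and any aryl ester that forms is aminolysed under the same conditions.

Step 4
Reactants: 7 2-(4-hydroxyphenyl)-N-methoxy-N-methylacetamide
Product: 8 N-methoxy-N-methyl-2-[4-(triisopropylsilyloxy)phenyl]acetamide
Conditions: i-Pr3SiCl, imidazole, DMF, 23 °C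
Reagents that add atoms: chlorotriisopropylsilane, CC(C)[Si](Cl)(C(C)C)C(C)C
Why: Standard silylation of a phenol; the bulky triisopropylsilyl ether is chosen because it should survive the carbanion, amidine and amide acetal steps that follow.

Step 5
Reactants: 9 methyl acetoacetate; 10 prenyl bromide
Product: 11 methyl 2-acetyl-5-methylhex-4-enoate
Conditions: K2CO3 (1.2 equiv), acetone, 56 °C; 9 in 1.3-fold excess
Reagents that add atoms: none
Why: Acetoacetic ester alkylation (SN2 of the stabilised enolate on a primary allylic bromide); the excess of 9 suppresses dialkylation.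

Step 6
Reactants: 11 methyl 2-acetyl-5-methylhex-4-enoate
Product: 12 methyl 3-methoxy-2-(3-methylbut-2-en-1-yl)but-2-enoate (E/Z mixture)
Conditions: HC(OMe)3, H2SO4 (cat.), MeOH, 23 °C; distillation
Reagents that add atoms: trimethyl orthoformate, COC(OC)OC
Why: Acid-catalysed ketalisation and loss of methanol, the usual conversion of a beta-keto ester into its beta-methoxy enoate; it fixes the methyl group on the oxygen that becomes the C5 methoxy group, and the catalytic acid in methanol should leave the trisubstituted alkene alone.

Step 7
Reactants: 12 methyl 3-methoxy-2-(3-methylbut-2-en-1-yl)but-2-enoate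
Product: 13 3-methoxy-2-(3-methylbut-2-en-1-yl)but-2-enoic acid
Conditions: KOH (3 equiv), MeOH/H2O 3:1, 65 °C; then 1 M HCl to pH 4, 0 °C
Reagents that add atoms: potassium hydroxide, [K+].[OH-]
Why: Saponification; the enol ether is inert to base, and a cold, only mildly acidic work-up should keep it from hydrolysing to the beta-keto acid.

Step 8
Reactants: 13 3-methoxy-2-(3-methylbut-2-en-1-yl)but-2-enoic acid; 5 (5R)-5-(prop-1-en-2-yl)oxolan-2-one
Product: 15 (5R)-3-[3-methoxy-2-(3-methylbut-2-en-1-yl)but-2-enoyl]-5-(prop-1-en-2-yl)oxolan-2-one, via acid chloride 14 (not isolated)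
Conditions: 13, 1-chloro-N,N,2-trimethylprop-1-en-1-amine, CH2Cl2, 0 °C; separately 5, LiN(SiMe3)2 (2.1 equiv), THF, −78 °C; solution of 14 added, −78 → −40 °C; aq. NH4Cl
Reagents that add atoms: none
Why: Crossed Claisen C-acylation of a lithium lactone enolate by an acid chloride; the chloroenamine makes 14 without HCl, the second equivalent of base takes up the more acidic product, the new centre at C8 is epimerisable and left undefined, and the carbinol carbon of 5 is not acidic and stays R.

Step 9
Reactants: 15 (5R)-3-[3-methoxy-2-(3-methylbut-2-en-1-yl)but-2-enoyl]-5-(prop-1-en-2-yl)oxolan-2-one; 8 N-methoxy-N-methyl-2-[4-(triisopropylsilyloxy)phenyl]acetamide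
Product: 16 (5R)-3-{3-methoxy-2-(3-methylbut-2-en-1-yl)-5-oxo-6-[4-(triisopropylsilyloxy)phenyl]hex-3-enoyl}-5-(prop-1-en-2-yl)oxolan-2-one
Conditions: LiN(i-Pr)2 (2.3 equiv), THF, −78 °C, 1 h; 8 (1.2 equiv), −78 → −30 °C; AcOH/NaOAc buffer (pH 5), −30 → 0 °C
Reagents that add atoms: none
Why: Terminal acylation of a 1,3-dicarbonyl dianion by an N-methoxy-N-methylamide; the first equivalent forms the beta-keto lactone enolate, the second removes a proton from the methyl group on the enol ether carbon to give a carbanion delocalised through C5=C6 and C7 onto the lactone oxygen, and this last-formed terminus (C4a) is the most nucleophilic site. The chelated tetrahedral adduct holds the ketone back until work-up, so no more acidic C–H appears in the flask and the dianion is protected against premature ring closure by its own enolate.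

Step 10
Reactants: 16 (5R)-3-{3-methoxy-2-(3-methylbut-2-en-1-yl)-5-oxo-6-[4-(triisopropylsilyloxy)phenyl]hex-3-enoyl}-5-(prop-1-en-2-yl)oxolan-2-one
Product: 17 1-{2,4-dihydroxy-3-[(2R)-2-hydroxy-3-methylbut-3-en-1-yl]-6-methoxy-5-(3-methylbut-2-en-1-yl)phenyl}-2-[4-(triisopropylsilyloxy)phenyl]ethan-1-one
Conditions: DBU (1.5 equiv), MeCN (0.02 M), 0 → 50 °C; pH 5 phosphate buffer
Reagents that add atoms: none
Why: Proposed new method: DBU removes the C6 proton (or a C4a proton of the double-bond isomer) in equilibrium with the more acidic but unproductive C8 proton, and the resulting dienolate attacks the lactone carbonyl C8a through C4a. The tetrahedral intermediate expels the side-chain oxygen, which is a far better leaving group than either carbon substituent, and the 2-acylcyclohexenedione so formed tautomerises irreversibly to the phenoxide of 17. The closest known reaction type is the base-mediated Claisen (Dieckmann-type) cyclisation of open-chain beta-polyketo esters to acylphloroglucinols; new here are the lactone as electrophile, which releases the carbinol, and the methyl enol ether inside the chain, which keeps the C5 oxygen as methoxy. Ring A closes in a 6-(enolendo)-exo-trig mode, which is geometrically easy because the C5=C6 bond of the dienolate lies inside the forming ring. No stereocentre is formed: the carbinol carbon is not acidic and its C–O bond is not broken, so the R configuration of 5 passes on unchanged, and the epimeric centres C6 and C8 become sp2. The step needs C-acylation at C4a to win over internal O-attack at C7 (retro-Claisen loss of the lactone) and over aldol closure of the benzylic methylene onto C7; with about one equivalent of a non-nucleophilic amidine the chain stays in the mono-anion manifold, where C7 is an enolate carbon in either tautomer and the lactone carbonyl is the only electrophile left. O-attack of the dienolate on the lactone would need an eight-membered ring, and expelling a lactone enolate from C7 is much less favourable than expelling an alkoxide from C8a. High dilution suppresses intermolecular acyl transfer.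

Step 11
Reactants: 17 1-{2,4-dihydroxy-3-[(2R)-2-hydroxy-3-methylbut-3-en-1-yl]-6-methoxy-5-(3-methylbut-2-en-1-yl)phenyl}-2-[4-(triisopropylsilyloxy)phenyl]ethan-1-one
Product: 19 7-hydroxy-8-[(2R)-2-hydroxy-3-methylbut-3-en-1-yl]-5-methoxy-6-(3-methylbut-2-en-1-yl)-3-[4-(triisopropylsilyloxy)phenyl]-4H-chromen-4-one, via enaminone 18 (not isolated)
Conditions: Me2NCH(OMe)2 (2.5 equiv), THF, 50 °C; then AcOH (cat.), MeOH, 23 °C
Reagents that add atoms: N,N-dimethylformamide dimethyl acetal, COC(OC)N(C)C
Why: Isoflavone synthesis from a 2-hydroxydeoxybenzoin: the amide acetal condenses at the activated benzylic methylene to enaminone 18, and the C8a hydroxyl, the only one ortho to the ketone, displaces dimethylamine by addition–elimination. The moderate temperature should avoid O-methylation of the C7 phenol, and the methanol treatment returns any amide acetal formed at the carbinol.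

Step 12
Reactants: 19 7-hydroxy-8-[(2R)-2-hydroxy-3-methylbut-3-en-1-yl]-5-methoxy-6-(3-methylbut-2-en-1-yl)-3-[4-(triisopropylsilyloxy)phenyl]-4H-chromen-4-one
Product: 20 7-hydroxy-8-[(2R)-2-hydroxy-3-methylbut-3-en-1-yl]-3-(4-hydroxyphenyl)-5-methoxy-6-(3-methylbut-2-en-1-yl)-4H-chromen-4-one
Conditions: Bu4NF (1.1 equiv), AcOH (1.1 equiv), THF, 0 °C
Reagents that add atoms: none
Why: Fluoride cleavage of an aryl silyl ether; buffering with acetic acid keeps the medium near neutral, so the chromenone is not opened and the alkenes and the carbinol are untouched.

## Compound list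

1 | methyl 4-chloro-4-oxobutanoate | COC(=O)CCC(Cl)=O | starting material
2 | isopropenylmagnesium bromide | C=C(C)[Mg]Br | starting material
3 | methyl 5-methyl-4-oxohex-5-enoate | C=C(C)C(=O)CCC(=O)OC | intermediate
4 | methyl (4R)-4-hydroxy-5-methylhex-5-enoate | C=C(C)[C@H](O)CCC(=O)OC | intermediate
5 | (5R)-5-(prop-1-en-2-yl)oxolan-2-one | C=C(C)[C@H]1CCC(=O)O1 | intermediate
6 | 4-hydroxyphenylacetic acid | OC(=O)Cc1ccc(O)cc1 | starting material
7 | 2-(4-hydroxyphenyl)-N-methoxy-N-methylacetamide | CON(C)C(=O)Cc1ccc(O)cc1 | intermediate
8 | N-methoxy-N-methyl-2-[4-(triisopropylsilyloxy)phenyl]acetamide | CON(C)C(=O)Cc1ccc(O[Si](C(C)C)(C(C)C)C(C)C)cc1 | intermediate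
9 | methyl acetoacetate | CC(=O)CC(=O)OC | starting material
10 | prenyl bromide (1-bromo-3-methylbut-2-ene) | CC(C)=CCBr | starting material
11 | methyl 2-acetyl-5-methylhex-4-enoate | CC(=O)C(CC=C(C)C)C(=O)OC | intermediate
12 | methyl 3-methoxy-2-(3-methylbut-2-en-1-yl)but-2-enoate (E/Z mixture) | COC(C)=C(CC=C(C)C)C(=O)OC | intermediate
13 | 3-methoxy-2-(3-methylbut-2-en-1-yl)but-2-enoic acid | COC(C)=C(CC=C(C)C)C(=O)O | intermediate
14 | 3-methoxy-2-(3-methylbut-2-en-1-yl)but-2-enoyl chloride | COC(C)=C(CC=C(C)C)C(Cl)=O | intermediate
15 | (5R)-3-[3-methoxy-2-(3-methylbut-2-en-1-yl)but-2-enoyl]-5-(prop-1-en-2-yl)oxolan-2-one (epimers at C3 of the lactone) | C=C(C)[C@H]1CC(C(=O)C(CC=C(C)C)=C(C)OC)C(=O)O1 | intermediate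
16 | (5R)-3-{3-methoxy-2-(3-methylbut-2-en-1-yl)-5-oxo-6-[4-(triisopropylsilyloxy)phenyl]hex-3-enoyl}-5-(prop-1-en-2-yl)oxolan-2-one (precursor of the key step; tautomer and epimer mixture) | C=C(C)[C@H]1CC(C(=O)C(CC=C(C)C)C(OC)=CC(=O)Cc2ccc(O[Si](C(C)C)(C(C)C)C(C)C)cc2)C(=O)O1 | intermediate
17 | 1-{2,4-dihydroxy-3-[(2R)-2-hydroxy-3-methylbut-3-en-1-yl]-6-methoxy-5-(3-methylbut-2-en-1-yl)phenyl}-2-[4-(triisopropylsilyloxy)phenyl]ethan-1-one (product of the key step) | C=C(C)[C@H](O)Cc1c(O)c(CC=C(C)C)c(OC)c(C(=O)Cc2ccc(O[Si](C(C)C)(C(C)C)C(C)C)cc2)c1O | intermediate
18 | 1-{2,4-dihydroxy-3-[(2R)-2-hydroxy-3-methylbut-3-en-1-yl]-6-methoxy-5-(3-methylbut-2-en-1-yl)phenyl}-3-(dimethylamino)-2-[4-(triisopropylsilyloxy)phenyl]prop-2-en-1-one | C=C(C)[C@H](O)Cc1c(O)c(CC=C(C)C)c(OC)c(C(=O)C(=CN(C)C)c2ccc(O[Si](C(C)C)(C(C)C)C(C)C)cc2)c1O | intermediate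
19 | 7-hydroxy-8-[(2R)-2-hydroxy-3-methylbut-3-en-1-yl]-5-methoxy-6-(3-methylbut-2-en-1-yl)-3-[4-(triisopropylsilyloxy)phenyl]-4H-chromen-4-one | C=C(C)[C@H](O)Cc1c(O)c(CC=C(C)C)c(OC)c2c(=O)c(-c3ccc(O[Si](C(C)C)(C(C)C)C(C)C)cc3)coc12 | intermediate
20 | 7-hydroxy-8-[(2R)-2-hydroxy-3-methylbut-3-en-1-yl]-3-(4-hydroxyphenyl)-5-methoxy-6-(3-methylbut-2-en-1-yl)-4H-chromen-4-one | C=C(C)[C@H](O)Cc1c(O)c(CC=C(C)C)c(OC)c2c(=O)c(-c3ccc(O)cc3)coc12 | target

## Step count and least certain steps

Total: 12 steps. Longest linear sequence: 8 steps (steps 5–12, from methyl acetoacetate 9). Lactone 5 (steps 1–2) and amide 8 (steps 3–4) are made in two short side branches.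

**Step 10 (key step, proposed new method).**
- Risk: the stabilised dienolate may add to the lactone carbonyl too slowly. Slower base-mediated processes would then take over: cleavage of the C7–C8 bond by internal O-attack at C7 with loss of the lactone, or aldol closure of the benzylic methylene onto C7.
- Fallback: the lactone is replaced by an open-chain methyl ester, for which the methoxide-type Claisen cyclisation to acylphloroglucinols is documented chemistry. The fallback sets out from hydroxy ester 4, which is intercepted before lactonisation (Et3SiCl, imidazole, DMF) as the silyl ether ester F1. The lithium enolate of F1 is acylated with 14 to the beta-keto ester F2, and the dianion of F2 is acylated with 8 to the open-chain triketide ester F3, by the operations of steps 8 and 9. Mg(OMe)2 in MeOH at reflux should close ring A of F3 with loss of methanol to the silyl-protected deoxybenzoin F4. Pyridinium p-toluenesulfonate in MeOH then removes the triethylsilyl ether, and the route is rejoined at 17.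

**Step 9.**
- Risk: proton transfer from the benzylic methylene of 8 to the strongly basic dianion can quench the carbanion before it adds. Incomplete second deprotonation of 15 is the other weak point.
- Fallback: the acyl donor is exchanged for an aldehyde and the oxidation level is corrected afterwards. The fallback sets out from 8, which i-Bu2AlH (THF, −78 °C) reduces to the arylacetaldehyde F5. The dianion of 15 should add to F5 at −78 °C faster than the aldehyde is enolised, to give the hydroxy ketone F6. Dess–Martin periodinane (NaHCO3, CH2Cl2, 0 °C) oxidises the new carbinol to the C4 ketone, and the route is rejoined at 16.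

**Step 8.**
- Risk: O-acylation of the lactone enolate, or dehydrochlorination of 14 to a vinylketene by the excess amide base, would divert the acyl donor. A hindered, donor-substituted acid chloride is a slow C-acylating agent.
- Fallback: decarboxylative acylation under near-neutral conditions. The fallback sets out from 5: LiN(i-Pr)2 and then CO2 give the lactone carboxylic acid F7. Acid 13 is converted with 1,1'-carbonyldiimidazole into the acyl imidazole F8. The magnesium enolate of F7 (MgCl2, Et3N, MeCN) is C-acylated by F8 and loses CO2 on mildly acidic work-up, and the route is rejoined at 15.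

**Step 11.**
- Risk: methylation of the acidic C7 phenol by the amide acetal, or incomplete closure onto the hindered, hydrogen-bonded C8a hydroxyl, would lower the yield of the chromenone.
- Fallback: base-mediated C-formylation in place of the amide acetal. The fallback sets out from 17. NaH (5 equiv) and ethyl formate in THF at 0 → 23 °C formylate the benzylic carbon of the polyanion, and the formyl ketone closes onto the C8a oxygen to the 2-hydroxyisoflavanone F9. Brief warming in AcOH dehydrates F9, and the route is rejoined at 19. No methylating agent is present, and a formate that may form at the carbinol is removed by K2CO3 in MeOH.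

## Further compounds

F1 | step 10 | methyl (4R)-5-methyl-4-(triethylsilyloxy)hex-5-enoate | C=C(C)[C@H](O[Si](CC)(CC)CC)CCC(=O)OC
F2 | step 10 | methyl 5-methoxy-4-(3-methylbut-2-en-1-yl)-2-[(2R)-3-methyl-2-(triethylsilyloxy)but-3-en-1-yl]-3-oxohex-4-enoate | C=C(C)[C@H](O[Si](CC)(CC)CC)CC(C(=O)OC)C(=O)C(CC=C(C)C)=C(C)OC
F3 | step 10 | methyl 5-methoxy-4-(3-methylbut-2-en-1-yl)-2-[(2R)-3-methyl-2-(triethylsilyloxy)but-3-en-1-yl]-3,7-dioxo-8-[4-(triisopropylsilyloxy)phenyl]oct-5-enoate | C=C(C)[C@H](O[Si](CC)(CC)CC)CC(C(=O)OC)C(=O)C(CC=C(C)C)C(OC)=CC(=O)Cc1ccc(O[Si](C(C)C)(C(C)C)C(C)C)cc1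
F4 | step 10 | 1-{2,4-dihydroxy-6-methoxy-5-(3-methylbut-2-en-1-yl)-3-[(2R)-3-methyl-2-(triethylsilyloxy)but-3-en-1-yl]phenyl}-2-[4-(triisopropylsilyloxy)phenyl]ethan-1-one | C=C(C)[C@H](O[Si](CC)(CC)CC)Cc1c(O)c(CC=C(C)C)c(OC)c(C(=O)Cc2ccc(O[Si](C(C)C)(C(C)C)C(C)C)cc2)c1O
F5 | step 9 | 2-[4-(triisopropylsilyloxy)phenyl]acetaldehyde | O=CCc1ccc(O[Si](C(C)C)(C(C)C)C(C)C)cc1
F6 | step 9 | (5R)-3-{5-hydroxy-3-methoxy-2-(3-methylbut-2-en-1-yl)-6-[4-(triisopropylsilyloxy)phenyl]hex-2-enoyl}-5-(prop-1-en-2-yl)oxolan-2-one | C=C(C)[C@H]1CC(C(=O)C(CC=C(C)C)=C(OC)CC(O)Cc2ccc(O[Si](C(C)C)(C(C)C)C(C)C)cc2)C(=O)O1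
F7 | step 8 | (5R)-2-oxo-5-(prop-1-en-2-yl)oxolane-3-carboxylic acid | C=C(C)[C@H]1CC(C(=O)O)C(=O)O1
F8 | step 8 | 1-(1H-imidazol-1-yl)-3-methoxy-2-(3-methylbut-2-en-1-yl)but-2-en-1-one | COC(C)=C(CC=C(C)C)C(=O)n1ccnc1
F9 | step 11 | 2,7-dihydroxy-8-[(2R)-2-hydroxy-3-methylbut-3-en-1-yl]-5-methoxy-6-(3-methylbut-2-en-1-yl)-3-[4-(triisopropylsilyloxy)phenyl]chroman-4-one | C=C(C)[C@H](O)Cc1c(O)c(CC=C(C)C)c(OC)c2C(=O)C(c3ccc(O[Si](C(C)C)(C(C)C)C(C)C)cc3)C(O)Oc12
A1 | alternative 1 | 7-(tert-butyldimethylsilyloxy)-3-[4-(tert-butyldimethylsilyloxy)phenyl]-8-{[(2R,3R)-3-(hydroxymethyl)-3-methyloxiran-2-yl]methyl}-5-methoxy-6-(3-methylbut-2-en-1-yl)-4H-chromen-4-one | OC[C@@]1(C)O[C@@H]1Cc1c(O[Si](C)(C)C(C)(C)C)c(CC=C(C)C)c(OC)c2c(=O)c(-c3ccc(O[Si](C)(C)C(C)(C)C)cc3)coc12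
A2 | alternative 1 | 7-(tert-butyldimethylsilyloxy)-3-[4-(tert-butyldimethylsilyloxy)phenyl]-8-[(2E)-4-hydroxy-3-methylbut-2-en-1-yl]-5-methoxy-6-(3-methylbut-2-en-1-yl)-4H-chromen-4-one | OC/C(C)=C/Cc1c(O[Si](C)(C)C(C)(C)C)c(CC=C(C)C)c(OC)c2c(=O)c(-c3ccc(O[Si](C)(C)C(C)(C)C)cc3)coc12
A3 | alternative 2 | (2R)-1-[7-acetoxy-3-(4-acetoxyphenyl)-5-methoxy-6-(3-methylbut-2-en-1-yl)-4-oxo-4H-chromen-8-yl]-3-methylbut-3-en-2-yl acetate | C=C(C)[C@H](OC(C)=O)Cc1c(OC(C)=O)c(CC=C(C)C)c(OC)c2c(=O)c(-c3ccc(OC(C)=O)cc3)coc12
A4 | alternative 2 | (2Z)-2-(4-acetoxyphenyl)-3-{3-acetoxy-2-[(2R)-2-acetoxy-3-methylbut-3-en-1-yl]-5-methoxy-4-(3-methylbut-2-en-1-yl)phenoxy}prop-2-enoyl chloride | C=C(C)[C@H](OC(C)=O)Cc1c(OC(C)=O)c(CC=C(C)C)c(OC)cc1O/C=C(\C(Cl)=O)c1ccc(OC(C)=O)cc1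
A5 | alternative 3 | 4-[(2R)-2-(tert-butyldimethylsilyloxy)-3-methylbut-3-en-1-yl]-2-(3-methylbut-2-en-1-yl)-3,5-bis(triisopropylsilyloxy)phenol | C=C(C)[C@H](O[Si](C)(C)C(C)(C)C)Cc1c(O[Si](C(C)C)(C(C)C)C(C)C)cc(O)c(CC=C(C)C)c1O[Si](C(C)C)(C(C)C)C(C)C
A6 | alternative 3 | 2-[(2R)-2-(tert-butyldimethylsilyloxy)-3-methylbut-3-en-1-yl]-3-(triisopropylsilyloxy)cyclobut-2-en-1-one | C=C(C)[C@H](O[Si](C)(C)C(C)(C)C)CC1=C(O[Si](C(C)C)(C(C)C)C(C)C)CC1=O
A7 | alternative 3 | triisopropyl[(5-methylhex-4-en-1-yn-1-yl)oxy]silane | CC(C)=CCC#CO[Si](C(C)C)(C(C)C)C(C)C
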